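**Plan**

1. Retrosynthesis: the two C(=O)–CH2 bonds of the 4-methylpent-3-enoyl groups are cut first (prenyl carbon as a sulfonyl carbanion, acyl carbon as a lactone carbonyl). This leads to a meso bis(β-lactone). The feature that allows it: on each cyclohexane ring the carbinol oxygen (on CH–OH) and the acyl carbon (on the neighbouring methyl-bearing quaternary carbon) are cis, so each ring is an opened cis-fused 7-oxabicyclo[4.2.0]octan-8-one.
2. In each bicycle the bond between the quaternary carbon and the carbinol carbon is cut together with the lactone C–O bond (aldol-lactonisation of an α-methyl ω-formyl acid). Both ring-exocyclic C=C bonds are cut last (Wittig), leaving a C4 bis-ylide and two copies of an α-silyloxy keto acid.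
3. Forward: the C20 diacid dialdehyde chain is joined first by a two-directional Wittig reaction. Ring A is closed, then ring B, and the two base-sensitive β,γ-unsaturated ketone side chains are completed last by opening the lactones.
4. Stereochemistry: the Z alkenes come from the Wittig reaction of an α-oxygenated ketone. The cis relation of oxygen and acyl group in each ring comes from the ring fusion of the four-membered lactone. The absolute sense of ring A comes from one enantiomer of HBTM and that of ring B from the other, so the two rings are mirror images and the product is meso.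

Key step: step 7

Assumption: the target is read as the meso diastereomer (the two rings are mirror images, both alkenes Z); the sense of induction of HBTM at the fully substituted enolates of steps 7 and 8 is not assigned in advance, and because antipodal rings are needed the two catalyst enantiomers can be exchanged between these steps without changing compound 18.

**Route**

Step 1
Reactants: 1 propanoic acid; 2 5-bromopent-1-ene
Product: 4 2-methylhept-6-enoic acid (racemic), via dilithium propanoate enediolate 3 (not isolated)
Conditions: LiN(iPr)2 (2.1 equiv), THF/DMPU, 0 °C; then 2, 0 °C to rt; aq. HCl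
Reagents that add atoms: none
Why: Alkylation of a carboxylic acid dianion (enediolate) with a primary alkyl bromide is a standard C-alkylation, and the stereocentre it creates is racemic and is erased when this carbon later becomes an enolate.

Step 2
Reactants: 4 2-methylhept-6-enoic acid
Product: 5 7-hydroxy-2-methyl-6-oxoheptanoic acid
Conditions: RuCl3·xH2O (1 mol%), KHSO5 (as the triple salt 2KHSO5·KHSO4·K2SO4), NaHCO3, EtOAc/MeCN/H2O, rt
Reagents that add atoms: potassium peroxymonosulfate, [K+].[O-]S(=O)(=O)OO
Why: Ruthenium tetroxide-catalysed ketohydroxylation of a terminal alkene places the ketone on the internal carbon and the hydroxyl group on the terminal one, because the secondary carbon of the ruthenate ester is oxidised further, and no stereocentre is formed.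

Step 3
Reactants: 5 7-hydroxy-2-methyl-6-oxoheptanoic acid
Product: 7 7-[(tert-butyldimethylsilyl)oxy]-2-methyl-6-oxoheptanoic acid, via bis-silylated silyl ester 6 (not isolated)
Conditions: TBSCl (2.3 equiv), imidazole, DMF, rt; then K2CO3 (cat.), MeOH/H2O, 0 °C; work-up at pH 4
Reagents that add atoms: tert-butyldimethylsilyl chloride, CC(C)(C)[Si](C)(C)Cl
Why: Silylation of a primary alcohol with a silyl chloride and imidazole is routine, and the silyl ester formed on the acid at the same time is cleaved by mild solvolysis while the silyl ether stays.

Step 4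
Reactants: 7 7-[(tert-butyldimethylsilyl)oxy]-2-methyl-6-oxoheptanoic acid (2.1 equiv); 8 butane-1,4-diylbis(triphenylphosphonium) dibromide
Product: 10 (6Z,10Z)-6,11-bis{[(tert-butyldimethylsilyl)oxy]methyl}-2,15-dimethylhexadeca-6,10-dienedioic acid, via 1,4-bis(triphenylphosphoranylidene)butane 9 (not isolated)
Conditions: 8, KN(SiMe3)2 (2.05 equiv), THF, 0 °C; then the potassium carboxylate of 7 (7 and KN(SiMe3)2, 1 equiv each), THF, −78 °C to rt; aq. HCl to pH 3
Reagents that add atoms: none
Why: Twofold Wittig olefination with a non-stabilised bis-ylide, which with α-alkoxy and α-silyloxy ketones at low temperature is known to put the new alkyl chain cis to the oxygenated carbon, so that both trisubstituted alkenes should form with the Z geometry of the target.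

Step 5
Reactants: 10 (6Z,10Z)-6,11-bis{[(tert-butyldimethylsilyl)oxy]methyl}-2,15-dimethylhexadeca-6,10-dienedioic acid
Product: 11 (6Z,10Z)-6,11-bis(hydroxymethyl)-2,15-dimethylhexadeca-6,10-dienedioic acid
Conditions: HF·pyridine, pyridine, THF, 0 °C to rt
Reagents that add atoms: none
Why: Fluoride-mediated desilylation of primary silyl ethers under buffered conditions leaves the allylic alcohols, the acids and the 1,5-diene untouched.

Step 6
Reactants: 11 (6Z,10Z)-6,11-bis(hydroxymethyl)-2,15-dimethylhexadeca-6,10-dienedioic acid
Product: 12 (6Z,10Z)-6,11-diformyl-2,15-dimethylhexadeca-6,10-dienedioic acid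
Conditions: TEMPO (20 mol%), PhI(OAc)2 (2.4 equiv), CH2Cl2, rt; used without delay
Reagents that add atoms: none
Why: Oxoammonium (TEMPO) oxidation with a hypervalent iodine co-oxidant stops at the aldehyde in anhydrous medium, tolerates carboxylic acids and is known to preserve the geometry of Z-configured enals.

Step 7
Reactants: 12 (6Z,10Z)-6,11-diformyl-2,15-dimethylhexadeca-6,10-dienedioic acid
Product: 15 (6Z)-6-formyl-2-methyl-10-[(1R,5Z,6S)-1-methyl-8-oxo-7-oxabicyclo[4.2.0]octan-5-ylidene]dec-6-enoic acid, via tosyl mixed anhydride 13 (not isolated), via isothiouronium enolate 14 (not isolated)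
Conditions: TsCl (1.0 equiv, slow addition), homobenzotetramisole (HBTM, 20 mol%) of the handedness required for 15, iPr2NEt (4 equiv), LiCl (1 equiv), CH2Cl2 (0.02 M), 0 °C to rt; stopped at partial conversion, 15 separated from neutral material and from recovered 12, which is recycled
Reagents that add atoms: none
Why: TsCl converts one carboxyl group into mixed anhydride 13, the isothiourea takes over the acyl group and iPr2NEt removes the only α-hydrogen to give the catalyst-bound enolate 14, whose α-carbon adds to the carbonyl carbon of the neighbouring enal, after which the syn alkoxide displaces the catalyst from the acyl carbon; the closest known reaction type is the nucleophile-catalysed aldol-lactonisation of ω-oxo acids, and the formation of α-quaternary β-lactones from disubstituted ammonium enolates and aldehydes is its known intermolecular counterpart. The six-membered carbocycle closes by a 6-exo-trig attack of an enolate that is exocyclic to the new ring (enolexo) on the aldehyde carbon, the four-membered lactone by a 4-exo-trig acyl substitution at the acyl isothiouronium carbon. The relative configuration of the new quaternary carbon and the new oxygen-bearing carbon is set by the ring fusion, since the aldol addition is reversible and only the aldolate with oxygen and acyl carbon on the same face of the six-membered ring can lactonise, which gives the cis relation of hydroxyl and acyl group found in the target; the absolute configuration of both centres follows from the enolate face left open by the phenyl group of the catalyst. Three selectivities are needed: 1,2-addition instead of conjugate addition to the enal, secured by the higher electrophilicity of the aldehyde carbon and by the chair-like six-membered transition state; retention of the Z enal, secured by its α,β-disubstitution, which disfavours reversible Lewis-base addition, and by the short reaction time; and reaction of one end only, secured by one equivalent of TsCl at partial conversion, separation of acid 15 from neutral doubly cyclised material and recycling of 12. Because the acid has a single α-position the enolate is regiodefined, which it could not be in the final ketone with its more acidic allylic α′-CH2 group.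

Step 8
Reactants: 15 (6Z)-6-formyl-2-methyl-10-[(1R,5Z,6S)-1-methyl-8-oxo-7-oxabicyclo[4.2.0]octan-5-ylidene]dec-6-enoic acid
Product: 18 (1R,5Z,6S)-1-methyl-5-{(4Z)-4-[(1S,6R)-1-methyl-8-oxo-7-oxabicyclo[4.2.0]octan-5-ylidene]butylidene}-7-oxabicyclo[4.2.0]octan-8-one (meso), via tosyl mixed anhydride 16 (not isolated), via isothiouronium enolate 17 (not isolated)
Conditions: TsCl (1.3 equiv), HBTM (20 mol%) of the handedness opposite to that used in step 7, iPr2NEt (4 equiv), LiCl (1 equiv), CH2Cl2 (0.02 M), 0 °C to rt
Reagents that add atoms: none
Why: The same nucleophile-catalysed aldol-lactonisation with the mirror-image catalyst should close ring B with the opposite absolute sense, the remote ring A having no influence, so that the two bicycles become mirror images (meso) while the cis ring fusion again fixes the relative configuration of the two new centres.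

Step 9
Reactants: 19 1-bromo-3-methylbut-2-ene; 20 sodium benzenesulfinate
Product: 21 [(3-methylbut-2-en-1-yl)sulfonyl]benzene (prenyl phenyl sulfone)
Conditions: DMF, rt
Reagents that add atoms: none
Why: SN2 S-alkylation of a sulfinate salt by a primary allylic bromide gives the allylic sulfone without allylic transposition.

Step 10
Reactants: 18 the meso bis(β-lactone); 21 prenyl phenyl sulfone (4.4 equiv)
Product: 23 meso-configured bis(β-keto sulfone) diol [each ring: 2-hydroxy-1-methyl-1-(4-methyl-2-(phenylsulfonyl)pent-3-enoyl); sulfonyl-bearing carbons unassigned], via lithiated prenyl phenyl sulfone 22 (not isolated)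
Conditions: 21, n-BuLi (4.2 equiv), THF, −78 °C; then 18, −78 °C; AcOH quench at −78 °C
Reagents that add atoms: none
Why: Acylation of an α-sulfonyl carbanion (which reacts at the carbon next to sulfur) by the strained lactone at its acyl carbon opens each four-membered ring to the β-alkoxide of a β-keto sulfone, whose immediate deprotonation by the second equivalent of carbanion blocks retro-aldol cleavage, and the ring stereocentres are not touched.

Step 11
Reactants: 23 the bis(β-keto sulfone) diol
Product: 25 CNP0297042.2 (meso diol diketone; full name in the compound list), via bis(diiodosamarium) dienolate 24 (not isolated)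
Conditions: SmI2 (5 equiv), THF/MeOH, −78 °C; pH 7 buffer
Reagents that add atoms: none
Why: Reductive desulfonylation of α-sulfonyl ketones by SmI2 is fast at low temperature, and kinetic protonation of the resulting dienolate at its α-carbon by methanol should give the deconjugated β,γ-unsaturated ketone without touching the β-hydroxy ketone or the ring stereocentres.

**Compound list**

1 | propanoic acid | CCC(=O)O | starting material
2 | 5-bromopent-1-ene | C=CCCCBr | starting material
3 | dilithium propanoate enediolate (formed in the flask) | CC=C(O[Li])O[Li] | intermediate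
4 | 2-methylhept-6-enoic acid (racemic) | C=CCCCC(C)C(=O)O | intermediate
5 | 7-hydroxy-2-methyl-6-oxoheptanoic acid | OCC(=O)CCCC(C)C(=O)O | intermediate
6 | tert-butyldimethylsilyl 7-[(tert-butyldimethylsilyl)oxy]-2-methyl-6-oxoheptanoate (formed in the flask) | CC(C)(C)[Si](C)(C)OCC(=O)CCCC(C)C(=O)O[Si](C)(C)C(C)(C)C | intermediate
7 | 7-[(tert-butyldimethylsilyl)oxy]-2-methyl-6-oxoheptanoic acid | CC(C)(C)[Si](C)(C)OCC(=O)CCCC(C)C(=O)O | intermediate
8 | butane-1,4-diylbis(triphenylphosphonium) dibromide | [Br-].[Br-].c1ccccc1[P+](c1ccccc1)(c1ccccc1)CCCC[P+](c1ccccc1)(c1ccccc1)c1ccccc1 | starting material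
9 | 1,4-bis(triphenylphosphoranylidene)butane (formed in the flask) | c1ccccc1P(c1ccccc1)(c1ccccc1)=CCCC=P(c1ccccc1)(c1ccccc1)c1ccccc1 | intermediate
10 | (6Z,10Z)-6,11-bis{[(tert-butyldimethylsilyl)oxy]methyl}-2,15-dimethylhexadeca-6,10-dienedioic acid | OC(=O)C(C)CCC/C(CO[Si](C)(C)C(C)(C)C)=C/CC/C=C(CO[Si](C)(C)C(C)(C)C)/CCCC(C)C(=O)O | intermediate
11 | (6Z,10Z)-6,11-bis(hydroxymethyl)-2,15-dimethylhexadeca-6,10-dienedioic acid | OC(=O)C(C)CCC/C(CO)=C/CC/C=C(CO)/CCCC(C)C(=O)O | intermediate
12 | (6Z,10Z)-6,11-diformyl-2,15-dimethylhexadeca-6,10-dienedioic acid | OC(=O)C(C)CCC/C(C=O)=C/CC/C=C(C=O)/CCCC(C)C(=O)O | intermediate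
13 | mono(p-toluenesulfonic) mixed anhydride of 12 (formed in the flask) | Cc1ccc(cc1)S(=O)(=O)OC(=O)C(C)CCC/C(C=O)=C/CC/C=C(C=O)/CCCC(C)C(=O)O | intermediate
14 | acyl isothiouronium enolate from 13 and HBTM (formed in the flask; the catalyst unit, a single enantiomer, is drawn without its configuration here and in 17) | [O-]C(=C(C)CCC/C(C=O)=C/CC/C=C(C=O)/CCCC(C)C(=O)O)[N+]1=C2Sc3ccccc3N2CCC1c1ccccc1 | intermediate
15 | (6Z)-6-formyl-2-methyl-10-[(1R,5Z,6S)-1-methyl-8-oxo-7-oxabicyclo[4.2.0]octan-5-ylidene]dec-6-enoic acid | O=C2[C@]1(C)CCC/C(=C/CC/C=C(C=O)/CCCC(C)C(=O)O)[C@@H]1O2 | intermediate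
16 | p-toluenesulfonic mixed anhydride of 15 (formed in the flask) | O=C2[C@]1(C)CCC/C(=C/CC/C=C(C=O)/CCCC(C)C(=O)OS(=O)(=O)c3ccc(C)cc3)[C@@H]1O2 | intermediate
17 | acyl isothiouronium enolate from 16 and HBTM (formed in the flask) | O=C2[C@]1(C)CCC/C(=C/CC/C=C(C=O)/CCCC(C)=C([O-])[N+]3=C4Sc5ccccc5N4CCC3c3ccccc3)[C@@H]1O2 | intermediate
18 | (1R,5Z,6S)-1-methyl-5-{(4Z)-4-[(1S,6R)-1-methyl-8-oxo-7-oxabicyclo[4.2.0]octan-5-ylidene]butylidene}-7-oxabicyclo[4.2.0]octan-8-one (meso bis(β-lactone)) | O=C2[C@]1(C)CCC/C(=C/CC/C=C3/CCC[C@](C)(C4=O)[C@@H]3O4)[C@@H]1O2 | intermediate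
19 | 1-bromo-3-methylbut-2-ene | CC(C)=CCBr | starting material
20 | sodium benzenesulfinate | [Na+].[O-]S(=O)c1ccccc1 | starting material
21 | [(3-methylbut-2-en-1-yl)sulfonyl]benzene | CC(C)=CCS(=O)(=O)c1ccccc1 | intermediate
22 | [1-lithio-3-methylbut-2-en-1-yl)sulfonyl]benzene, the lithiated sulfone (formed in the flask) | CC(C)=CC([Li])S(=O)(=O)c1ccccc1 | intermediate
23 | bis(β-keto sulfone) diol: the target skeleton with a phenylsulfonyl group on each CH2 between ketone and alkene, ring centres as in 18, sulfonyl-bearing carbons unassigned | CC(C)=CC(S(=O)(=O)c1ccccc1)C(=O)[C@]1(C)CCC/C(=C/CC/C=C2/CCC[C@](C)(C(=O)C(C=C(C)C)S(=O)(=O)c3ccccc3)[C@@H]2O)[C@@H]1O | intermediate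
24 | bis(diiodosamarium) dienolate of the target (formed in the flask) | CC(C)=CC=C(O[Sm](I)I)[C@]1(C)CCC/C(=C/CC/C=C2/CCC[C@](C)(C(O[Sm](I)I)=CC=C(C)C)[C@@H]2O)[C@@H]1O | intermediate
25 | 1-[(1R,2S,3Z)-2-hydroxy-3-{(4Z)-4-[(2R,3S)-2-hydroxy-3-methyl-3-(4-methylpent-3-enoyl)cyclohexylidene]butylidene}-1-methylcyclohexyl]-4-methylpent-3-en-1-one (meso; CNP0297042.2) | CC(C)=CCC(=O)[C@]1(C)CCC/C(=C/CC/C=C2/CCC[C@](C)(C(=O)CC=C(C)C)[C@@H]2O)[C@@H]1O | target

**Step count and risks**

Total step count: 11. Longest linear sequence: 10 (steps 1 to 8, 10 and 11; step 9 is a side branch).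

The three steps most likely to fail:

Step 7 (and with it step 8). What may go wrong: enolisation of the α-branched acyl isothiouronium ion may be too slow, so that acyl transfer between molecules and hydrolysis win. Facial selectivity at a fully substituted enolate may be poor. The Z enal geometry may be lost through reversible Lewis-base addition. Fallback, which sets out from 2 and comes back at 18, builds the quaternary carbon only after ring closure. The dianion of acetic acid is alkylated with 2 to give hept-6-enoic acid F1. Ketohydroxylation as in step 2 gives 7-hydroxy-6-oxoheptanoic acid F2, and silylation as in step 3 gives 7-[(tert-butyldimethylsilyl)oxy]-6-oxoheptanoic acid F3. The double Wittig reaction with 8 as in step 4 gives (6Z,10Z)-6,11-bis{[(tert-butyldimethylsilyl)oxy]methyl}hexadeca-6,10-dienedioic acid F4. Desilylation gives (6Z,10Z)-6,11-bis(hydroxymethyl)hexadeca-6,10-dienedioic acid F5, and oxidation gives (6Z,10Z)-6,11-diformylhexadeca-6,10-dienedioic acid F6. F6 is an α-unbranched ω-formyl acid, the substrate class on which the aldol-lactonisation of aldehyde acids is established. With (R)-HBTM it should give the nor-methyl mono-lactone acid F7, and with (S)-HBTM the nor-methyl meso bis(β-lactone) F8. Deprotonation of F8 at both ring-fusion carbons with LiN(iPr)2 in THF at −78 °C and alkylation of the lactone enolates with MeI, which can only take place with retention of the cis ring fusion, gives 18.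

Step 4. What may go wrong: the basic ylide may enolise the ketone, and the Z selectivity may erode when the α-silyloxy ketone carries a long chain instead of a methyl group. Fallback, which sets out from 1 and comes back at 11, forms the same alkenes from the other side. The dianion of 1 is alkylated with an excess of 1,4-dibromobutane to give 6-bromo-2-methylhexanoic acid F9, which with triphenylphosphine in hot acetonitrile gives (5-carboxyhexyl)triphenylphosphonium bromide F10. Its ylide (excess PhLi, THF, −78 °C) is added to butanedial F11, freshly liberated from 2,5-dimethoxytetrahydrofuran with aqueous acid. The adduct is deprotonated once more with s-BuLi and the β-oxido ylide is trapped with formaldehyde. This three-component Wittig olefination is known to place the hydroxymethyl group cis to the chain that comes from the aldehyde, and should give diol diacid 11 directly, without the silyl ether.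

Step 10. What may go wrong: the sulfonyl carbanion may attack the allylic carbon–oxygen bond of the lactone instead of the acyl carbon, and the β-alkoxide ketone may undergo retro-aldol cleavage before it is deprotonated. Fallback, which sets out from 18 and comes back at 23, opens the lactones first with a nitrogen nucleophile that is known to attack only the acyl carbon. MeNHOMe·HCl and AlMe3 in CH2Cl2 at 0 °C give the bis(N-methoxy-N-methylamide) diol F12. An excess of 22 in THF at −78 °C then acylates at the amide (Weinreb ketone synthesis); the chelated tetrahedral adduct holds until the acidic quench, so that no free ketone meets an alkoxide, and 23 results.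

Further compounds
F1 | step 7 | hept-6-enoic acid | C=CCCCCC(=O)O
F2 | step 7 | 7-hydroxy-6-oxoheptanoic acid | OCC(=O)CCCCC(=O)O
F3 | step 7 | 7-[(tert-butyldimethylsilyl)oxy]-6-oxoheptanoic acid | CC(C)(C)[Si](C)(C)OCC(=O)CCCCC(=O)O
F4 | step 7 | (6Z,10Z)-6,11-bis{[(tert-butyldimethylsilyl)oxy]methyl}hexadeca-6,10-dienedioic acid | OC(=O)CCCC/C(CO[Si](C)(C)C(C)(C)C)=C/CC/C=C(CO[Si](C)(C)C(C)(C)C)/CCCCC(=O)O
F5 | step 7 | (6Z,10Z)-6,11-bis(hydroxymethyl)hexadeca-6,10-dienedioic acid | OC(=O)CCCC/C(CO)=C/CC/C=C(CO)/CCCCC(=O)O
F6 | step 7 | (6Z,10Z)-6,11-diformylhexadeca-6,10-dienedioic acid | OC(=O)CCCC/C(C=O)=C/CC/C=C(C=O)/CCCCC(=O)O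
F7 | step 7 | (6Z)-6-formyl-10-[(1R,5Z,6R)-8-oxo-7-oxabicyclo[4.2.0]octan-5-ylidene]dec-6-enoic acid (nor-methyl mono-lactone acid) | O=C2[C@@H]1CCC/C(=C/CC/C=C(C=O)/CCCCC(=O)O)[C@@H]1O2
F8 | step 7 | nor-methyl meso bis(β-lactone), 18 without its two methyl groups | O=C2[C@@H]1CCC/C(=C/CC/C=C3/CCC[C@H](C4=O)[C@@H]3O4)[C@@H]1O2
F9 | step 4 | 6-bromo-2-methylhexanoic acid | OC(=O)C(C)CCCCBr
F10 | step 4 | (5-carboxyhexyl)triphenylphosphonium bromide | OC(=O)C(C)CCCC[P+](c1ccccc1)(c1ccccc1)c1ccccc1.[Br-]
F11 | step 4 | butanedial | O=CCCC=O
F12 | step 10 | bis(N-methoxy-N-methylamide) diol, the target skeleton with C(=O)N(OMe)Me in place of each ketone side chain | CON(C)C(=O)[C@]1(C)CCC/C(=C/CC/C=C2/CCC[C@](C)(C(=O)N(C)OC)[C@@H]2O)[C@@H]1O
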